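How much target will the west run hold at 34 h, with a catalyst charge higher than in any earlier run? And how does the starting rate answer to catalyst and to partner?

* apparent order in [catalyst] of the starting rate, round the charge of the south-east run (the rate where two percent of its starting material have turned into target)
* apparent order in [partner] of the starting rate, round the charge of the south-east run (the rate where two percent of its starting material have turned into target)
* target in the west run at 34 h, as a share of the starting material charged

the same everywhere: starting material 0.0500 M
- south-east: partner 0.0400 M; catalyst 0.00250 M
- north-west: partner 0.0600 M; catalyst 0.00250 M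
- south: partner 0.0400 M; catalyst 0.00500 M
- west: partner 0.0400 M; catalyst 0.0110 M; time 34 h

| run | time / h | [target] / M |
|---|---|---|
| south-east run | 1.2 | 0.0033 |
| south-east run | 3.7 | 0.0092 |
| south-east run | 7.1 | 0.0139 |
| south-east run | 11 | 0.0180 |
| south-east run | 16 | 0.0207 |
| south-east run | 21 | 0.0221 |
| south-east run | 27 | 0.0236 |
| south-east run | 34 | 0.0247 |
| north-west run | 1.2 | 0.0048 |
| north-west run | 3.7 | 0.0114 |
| north-west run | 7.1 | 0.0183 |
| north-west run | 11 | 0.0223 |
| north-west run | 16 | 0.0247 |
| north-west run | 21 | 0.0260 |
| north-west run | 27 | 0.0262 |
| north-west run | 34 | 0.0269 |
| south run | 1.2 | 0.0068 |
| south run | 3.7 | 0.0151 |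
| south run | 7.1 | 0.0218 |
| south run | 11 | 0.0256 |
| south run | 16 | 0.0284 |
| south run | 21 | 0.0293 |
| south run | 27 | 0.0300 |
| south run | 34 | 0.0306 |

(each reading ± 3 × 10⁻⁴ M)

- Overall: starting material + partner -> target, with catalyst as catalyst.
- Constant volume, constant temperature.
- Readings of a species count what is bound in complexes too.
- An order is taken over about fifteen percent of the charge, up and down.

Start by counting turnovers. One turnover means that each catalyst molecule has made one target on average, so the first reading divided by the catalyst charge and by its time gives turnovers per hour, averaged over that first stretch:

south-east: 0.0033 M / (0.00250 M × 1.2 h) = 1.10 /h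
south: 0.0068 M / (0.00500 M × 1.2 h) = 1.13 /h

The two paces read close, and the scatter of one reading is worth 0.100 /h on the south-east pace. Twice the catalyst gave twice the target at the first reading, so I read an order in catalyst of 1.04. In the north-west run, the first reading stands 1.45 times that of the south-east run on 1.50 times the partner, which gives me an order in partner of 0.924, read over a wider step than the one asked and from single readings.

But you can't run the pace forward. At that pace the south-east run would reach 37.4 turnovers by 34 h, and its last reading shows 9.88.

So count what is missing instead. Take the smaller of the two charges, the limiting reagent, and subtract the target at 34 h. The south-east run leaves 0.0153 M. This is the gap, the charge of limiting reagent less the target made by that time. Partner is the limiting reagent in the south and west runs too, so the gap can be carried across: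

south gap: 0.00940 M
power of catalyst: ln(0.614) / ln(2.00) = −0.703
west gap: 0.00940 M × 2.20^(−0.703) = 0.00540 M
west target: 0.0400 M − 0.00540 M = 0.0346 M, or 69.2% of the starting material

That line rests on two readings and goes beyond them, so I hold it loosely.

The forecast gave 0.95 in catalyst, 0.85 in partner and 71% for the west run, arguing that “The plateaus suggest catalyst death rather than equilibrium”. My order in partner stands above its value, and my share stands below its value.

The west run holds 71.1% of the starting material, with orders of 1.0 in catalyst and 0.74 in partner, so the forecast held on all three.

    catalyst + starting material ⇌ catalyst-substrate complex (89.28 /M/h, 15.23 /h)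
    catalyst-substrate complex + partner → target + catalyst (196.2 /M/h)
    target + partner → side product (0.5328 /M/h)
    starting material → decomposed substrate (0.01566 /h)

Fitted with the main steps alone, the readings leave a residual of 11 in units of the scatter. The west gap comes to 0.00444 M against my 0.00540 M, a difference of 1.93% of the starting material. In the north-west run, where starting material is the limiting reagent, the gap reads 0.0231 M, wider than the 0.0153 M of the south-east run.

The numbers in the tables stem from a simulated flask on assumed constants.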